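## Retrosynthetic overview
1. Kanzonol X ⇒ its tris-MOM ether. Both prenyl groups are cut at once, because C8 and C3′ each sit between two oxygen substituents. This allows a twofold directed ortho-metalation (DoM) and prenylation of one intermediate.
2. Tris-MOM (R)-isoflavan ⇒ (R)-7,2′,4′-trihydroxyisoflavan ⇒ (R)-sativan, a Me→MOM exchange done before any alkene is present.
3. C3 stereocentre ⇒ Ru-catalysed asymmetric transfer hydrogenation with dynamic kinetic resolution (ATH-DKR) of the racemic isoflavanone. The free 7-OH drives in situ loss of the 4-OH.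
4. Isoflavanone ⇒ isoflavone ⇒ resorcinol + 2,4-dimethoxyphenylacetic acid + one carbon from DMF.
5. Ring order: rings A and B are purchased. Only the pyran C ring is built (Step 1), then reduced to the chroman (Steps 2–3).

Assumption: the stereocentre in the given SMILES is (3R), with CIP order C2 > C1′ > C4 > H. A one-pot operation without isolation counts as one step.

## Route

**Step 1**
Reactants: 1 resorcinol; 2 2,4-dimethoxyphenylacetic acid
Product: 4 7-hydroxy-2′,4′-dimethoxyisoflavone, formed via deoxybenzoin 3, 1-(2,4-dihydroxyphenyl)-2-(2,4-dimethoxyphenyl)ethanone (not isolated)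
Conditions: BF3·OEt2 (neat), 85 °C, 1.5 h; cool to 10 °C, add DMF, then MsCl/DMF, 55 °C, 2 h; aq. NaOAc work-up
Reagents that add atoms: DMF, CN(C)C=O (supplies C2–H)
Why: Friedel–Crafts acylation of resorcinol at C4 gives 3, and Vilsmeier-type formylation of its activated CH2 then closes onto the 2-OH in a one-pot deoxybenzoin isoflavone synthesis; no stereocentre is formed.

**Step 2**
Reactants: 4
Product: 5 (±)-7-hydroxy-2′,4′-dimethoxyisoflavanone
Conditions: 10% Pd/C, HCO2NH4 (4 equiv), MeOH, 60 °C, stopped when 4 is consumed; chromatograph or crystallise to remove any over-reduced racemic material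
Reagents that add atoms: none
Why: Catalytic transfer hydrogenation saturates the enone C2=C3 bond faster than it reduces the deactivated 2,4-dioxygenated aryl ketone, and C3 is deliberately formed racemic because Step 3 resets it.

**Step 3**
Reactants: 5
Product: 7 (3R)-7-hydroxy-2′,4′-dimethoxyisoflavan, (R)-sativan, formed via cis-(3R,4R)-isoflavan-4-ol 6 (not isolated)
Conditions: RuCl[(R,R)-TsDPEN](p-cymene) (5 mol %), HCO2H/Et3N, EtOAc, 50 °C
Reagents that add atoms: none
Why: In this Noyori–Ikariya ATH with DKR, Et3N epimerises C3 through the enol while the (R,R)-Ru–H reduces only the (3R)-ketone anti to the aryl group to give (4R)-cis-alcohol 6, whose para 7-OH then expels water to a p-quinone methide that a second Ru–H reduces, leaving C3 (R) as the only stereocentre.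

**Step 4**
Reactants: 7
Product: 8 (3R)-7,2′,4′-trihydroxyisoflavan
Conditions: BBr3 (5 equiv), CH2Cl2, −78 → 0 °C; MeOH quench
Reagents that add atoms: none
Why: Lewis-acid cleavage of the aryl methyl ethers is faster than opening of the chroman O–CH2 bond at ≤0 °C, no alkene is present yet, and the non-ionisable C3–H centre is untouched.

**Step 5**
Reactants: 8
Product: 9 (3R)-7,2′,4′-tris(methoxymethoxy)isoflavan
Conditions: NaH (4 equiv), MOMCl (4 equiv), DMF, 0 °C → rt, Ar
Reagents that add atoms: MOMCl, COCCl
Why: Exhaustive Williamson-type O-alkylation of the three phenoxides installs groups that serve as both protection and strong ortho-directing groups; C3 is not acidic to NaH.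

**Step 6**
Reactants: 9; 10 prenyl bromide (1-bromo-3-methylbut-2-ene)
Product: 11 (3R)-7,2′,4′-tris(methoxymethoxy)-8,3′-diprenylisoflavan
Conditions: n-BuLi (3 equiv), TMEDA, THF, 0 °C, 1.5 h; CuI (3 equiv), −78 → −30 °C; 10 (6 equiv), −78 °C → rt
Reagents that add atoms: prenyl bromide (10), CC(C)=CCBr
Why: In this twofold DoM, the two independent sites each flanked by two oxygens (C8 between O1 and 7-OMOM, C3′ between 2′- and 4′-OMOM) are the kinetically most acidic C–H bonds, far ahead of benzylic C3–H so there is no epimerisation, and the derived arylcopper species couple with prenyl bromide at its CH2 terminus (SN2).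

**Step 7**
Reactants: 11
Product: 12 Kanzonol X, (3R)-7,2′,4′-trihydroxy-8,3′-diprenylisoflavan
Conditions: 3 M aq. HCl, MeOH, 50 °C, about 45 min with close TLC control; NaHCO3 quench
Reagents that add atoms: none
Why: Acid-catalysed acetal methanolysis of phenolic MOM ethers is much faster under dilute protic conditions than hydroalkoxylation of the ortho-prenyl groups to dimethylchromans, and C3 is unaffected.

## Compound list
| No. | Name | SMILES | Role |
|---|---|---|---|
| 1 | resorcinol | Oc1cccc(O)c1 | starting material |
| 2 | 2,4-dimethoxyphenylacetic acid | COc1ccc(CC(=O)O)c(OC)c1 | starting material |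
| 3 | 1-(2,4-dihydroxyphenyl)-2-(2,4-dimethoxyphenyl)ethanone | COc1ccc(CC(=O)c2ccc(O)cc2O)c(OC)c1 | intermediate (not isolated) |
| 4 | 7-hydroxy-2′,4′-dimethoxyisoflavone | COc1ccc(-c2coc3cc(O)ccc3c2=O)c(OC)c1 | intermediate |
| 5 | (±)-7-hydroxy-2′,4′-dimethoxyisoflavanone | COc1ccc(C2COc3cc(O)ccc3C2=O)c(OC)c1 | intermediate |
| 6 | cis-(3R,4R)-7-hydroxy-2′,4′-dimethoxyisoflavan-4-ol | COc1ccc([C@@H]2COc3cc(O)ccc3[C@@H]2O)c(OC)c1 | intermediate (not isolated) |
| 7 | (3R)-7-hydroxy-2′,4′-dimethoxyisoflavan, (R)-sativan | COc1ccc([C@@H]2COc3cc(O)ccc3C2)c(OC)c1 | intermediate |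
| 8 | (3R)-7,2′,4′-trihydroxyisoflavan | Oc1ccc([C@@H]2COc3cc(O)ccc3C2)c(O)c1 | intermediate |
| 9 | (3R)-7,2′,4′-tris(methoxymethoxy)isoflavan | COCOc1ccc([C@@H]2COc3cc(OCOC)ccc3C2)c(OCOC)c1 | intermediate |
| 10 | prenyl bromide | CC(C)=CCBr | starting material |
| 11 | (3R)-7,2′,4′-tris(methoxymethoxy)-8,3′-diprenylisoflavan | COCOc1ccc([C@@H]2COc3c(CC=C(C)C)c(OCOC)ccc3C2)c(OCOC)c1CC=C(C)C | intermediate |
| 12 | Kanzonol X | CC(C)=CCc1c(O)ccc([C@@H]2COc3c(ccc(O)c3CC=C(C)C)C2)c1O | target |

## Summary
Total steps: 7. Longest linear sequence: 7 (fully linear).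

**Steps most likely to fail**
1. **Step 6 (double DoM and prenylation).** The risks are incomplete dilithiation, some C6 or C5′ lithiation, and mono-prenylated product.
   Fallback: install the prenyl groups before the rings are joined.
   - A single DoM/prenylation of 1,3-bis(MOMO)benzene gives a common building block.
   - A second lithiation converts part of it to the B-ring boronic acid.
   - Another part goes via the acetophenone, enaminone and I2 to 3-iodo-7-MOMO-8-prenylchromone.
   - Suzuki coupling gives the isoflavone. The Ru ATH-DKR tolerates prenyl groups, and the 4-OH is removed by Barton–McCombie deoxygenation.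
2. **Step 7 (acidic MOM removal next to prenyl groups).** The risk is cyclisation to 2,2-dimethylchromans.
   Fallback: replace MOM in Steps 5–6 with O-aryl N,N-diethylcarbamates, lithiated with s-BuLi/TMEDA at −78 °C. The phenols are then released reductively with LiAlH4 or Cp2Zr(H)Cl, so the prenylphenols never meet acid.
3. **Step 3 (domino ATH-DKR and deoxygenation).** The risks are stalling at alcohol 6, or tautomerisation of the quinone methide to the isoflav-3-ene, which would erode ee. If it only stalls, 6 can be reduced with Et3SiH/TFA, since no acid-labile groups are present at that stage.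
   Fallback: reduce 4 to the racemic isoflavan-4-ol, protect the phenol and dehydrate to the isoflav-3-ene. C3 is then set by Ir–phosphinooxazoline asymmetric hydrogenation, still before any prenyl group is present, and the route rejoins at Step 4.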